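Everything rests on cutting both aryl–C(CH3)2CH=CH2 bonds at once, back to a 6,5′-dibromo isoflavan and prenylboronic ester. One palladium-catalysed operation forges both quaternary benzylic carbons through the γ-carbon of the allyl unit and leaves the C3 stereocentre alone. It exploits that C6 of ring A (ortho to O7, para to O1) and C5′ of ring B (ortho to O4′, para to O2′) are the sites where the resorcinol-type rings brominate, so the halogens mark exactly the carbons to be alkylated. The precursor is the (3R)-isoflavan with three methoxymethyl-protected phenols and bromine at C6 and C5′.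

Key step: step 8

Assumption (step 6): the sense of induction of the iridium P,N catalyst on a 2′-alkoxy isoflav-3-ene is empirical; the catalyst antipode that delivers the 3R series is used, to be confirmed by chiral HPLC and chiroptical comparison with known (3R)-isoflavans.

Assumption (step 8): the ligand is the member of the bulky dialkylbiarylphosphine family that shows the highest branched preference on a model 2-(methoxymethoxy)bromoarene; the reasoning below does not depend on which member that is.

Step 1
Reactants: 1 2,4-dihydroxybenzaldehyde; 2 2,4-dihydroxyphenylacetic acid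
Product: 3 7-acetoxy-3-(2,4-diacetoxyphenyl)-2H-chromen-2-one
Conditions: Ac2O, Et3N, 110 °C
Reagents that add atoms: acetic anhydride, CC(=O)OC(C)=O
Why: Perkin–Oglialoro condensation: the mixed anhydride of the arylacetic acid condenses with the aldehyde, the ortho oxygen of the salicylaldehyde closes the lactone and the other three phenols are acetylated; any benzofuranone formed from the 2-hydroxyarylacetic acid should funnel to the same, more stable coumarin.

Step 2
Reactants: 3 7-acetoxy-3-(2,4-diacetoxyphenyl)-2H-chromen-2-one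
Product: 4 7-hydroxy-3-(2,4-dihydroxyphenyl)-2H-chromen-2-one
Conditions: conc. HCl (cat.), MeOH, reflux
Reagents that add atoms: none
Why: Acid-catalysed transesterification should strip the three aryl acetates, while the coumarin lactone, which recloses spontaneously, is expected to persist.

Step 3
Reactants: 4 7-hydroxy-3-(2,4-dihydroxyphenyl)-2H-chromen-2-one
Product: 5 3-[2,4-bis(methoxymethoxy)phenyl]-7-(methoxymethoxy)-2H-chromen-2-one
Conditions: MOMCl (4 equiv), K2CO3, DMF, 0 °C → rt
Reagents that add atoms: chloromethyl methyl ether, COCCl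
Why: Williamson-type O-alkylation of the three phenoxides; masking every phenol at this stage leaves the lactone oxygen as the only phenol that the next step unveils, which fixes the direction of the later ring closure.

Step 4
Reactants: 5 3-[2,4-bis(methoxymethoxy)phenyl]-7-(methoxymethoxy)-2H-chromen-2-one
Product: 6 (Z)-2-[2,4-bis(methoxymethoxy)phenyl]-3-[2-hydroxy-4-(methoxymethoxy)phenyl]prop-2-en-1-ol
Conditions: DIBAL-H (5 equiv), CH2Cl2, −78 → 0 °C; aq. Rochelle salt
Reagents that add atoms: none
Why: 1,2-Reduction of the α,β-unsaturated lactone through the lactol to the allylic diol; the alkene geometry imposed by the coumarin ring is carried over as Z, and the hydride at low temperature should touch neither the acetals nor the alkene.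

Step 5
Reactants: 6 (Z)-2-[2,4-bis(methoxymethoxy)phenyl]-3-[2-hydroxy-4-(methoxymethoxy)phenyl]prop-2-en-1-ol
Product: 7 3-[2,4-bis(methoxymethoxy)phenyl]-7-(methoxymethoxy)-2H-chromene
Conditions: PPh3, DIAD, THF, 0 °C → rt
Reagents that add atoms: none
Why: Intramolecular Mitsunobu etherification: the single free phenol displaces the activated primary allylic alcohol (6-exo-tet) and closes the pyran ring of the isoflav-3-ene.

Step 6
Reactants: 7 3-[2,4-bis(methoxymethoxy)phenyl]-7-(methoxymethoxy)-2H-chromene
Product: 8 (3R)-3-[2,4-bis(methoxymethoxy)phenyl]-7-(methoxymethoxy)chromane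
Conditions: H2 (50 bar), [Ir(cod)(chiral phosphino-oxazoline)]BArF (1–2 mol %), CH2Cl2, rt
Reagents that add atoms: none
Why: Iridium-catalysed asymmetric hydrogenation of a trisubstituted aryl alkene with a chiral P,N ligand, a reaction type known for protected 3-aryl-2H-chromenes; the ligand pocket selects the face of C3=C4 that receives hydrogen and so sets C3 as R.

Step 7
Reactants: 8 (3R)-3-[2,4-bis(methoxymethoxy)phenyl]-7-(methoxymethoxy)chromane
Product: 9 (3R)-6-bromo-3-[5-bromo-2,4-bis(methoxymethoxy)phenyl]-7-(methoxymethoxy)chromane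
Conditions: NBS (2.05 equiv), MeCN, −10 → 0 °C, dark
Reagents that add atoms: N-bromosuccinimide, O=C1CCC(=O)N1Br
Why: Electrophilic aromatic bromination: each resorcinol-type ring should react at the carbon para to one oxygen and ortho to the other (C6, C5′), the carbons between two oxygens (C8, C3′) being more shielded, and the polar, non-radical conditions should spare C4–H, C3 and the acetals.

Step 8
Reactants: 9 (3R)-6-bromo-3-[5-bromo-2,4-bis(methoxymethoxy)phenyl]-7-(methoxymethoxy)chromane; 10 prenylboronic acid pinacol ester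
Product: 11 (3R)-3-[2,4-bis(methoxymethoxy)-5-(2-methylbut-3-en-2-yl)phenyl]-7-(methoxymethoxy)-6-(2-methylbut-3-en-2-yl)chromane
Conditions: 10 (4 equiv), aminobiphenyl palladacycle precatalyst of a bulky dialkylbiarylphosphine (5 mol % per C–Br), 0.5 M aq. K3PO4, MeCN, 70 °C
Reagents that add atoms: none
Why: Suzuki–Miyaura allyl–aryl coupling run twice in one flask: Pd(0) inserts into each electron-rich C–Br bond, the oxo-ligated aryl palladium transmetalates with the allylboronate through a cyclic SE2′ transition state that binds the γ-carbon of the prenyl unit to palladium, and the tertiary σ-allyl aryl palladium reductively eliminates to the 1,1-dimethylallyl arene. The closest known reaction type is the ligand-controlled γ-selective coupling of 3,3-disubstituted allylboronates with aryl halides. No ring is closed and no stereocentre is created; C3 is remote from both reacting carbons and carries no hydrogen acidic enough for aqueous phosphate, so its R configuration should be retained. The step needs branched over linear allyl transfer, which the bulky monophosphine should secure by making reductive elimination faster than σ–π–σ migration of palladium to the primary terminus. It also needs the correct sites, and these are fixed by the bromine atoms at C6 (ortho to O7, para to O1) and C5′ (ortho to O4′, para to O2′). Both sites carry one small ortho OMOM group and one ortho hydrogen, so one catalyst and one set of conditions should serve both C–Br bonds.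

Step 9
Reactants: 11 (3R)-3-[2,4-bis(methoxymethoxy)-5-(2-methylbut-3-en-2-yl)phenyl]-7-(methoxymethoxy)-6-(2-methylbut-3-en-2-yl)chromane
Product: 12 Manuifolin E, (3R)-3-[2,4-dihydroxy-5-(2-methylbut-3-en-2-yl)phenyl]-6-(2-methylbut-3-en-2-yl)chroman-7-ol
Conditions: HCl (ca. 1 M, from conc. aq. HCl), MeOH, 0 → 20 °C
Reagents that add atoms: none
Why: Acid-catalysed acetal cleavage (transacetalisation to methanol) should free the three phenols; protonating a vinyl group would give only a secondary cation beside a quaternary carbon, so dilute acid at or below room temperature should not close rings onto the neighbouring phenols, and C3 is not involved.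

Compound list
1 | 2,4-dihydroxybenzaldehyde | O=Cc1ccc(O)cc1O | starting material
2 | 2,4-dihydroxyphenylacetic acid | OC(=O)Cc1ccc(O)cc1O | starting material
3 | 7-acetoxy-3-(2,4-diacetoxyphenyl)-2H-chromen-2-one | CC(=O)Oc1ccc2cc(-c3ccc(OC(C)=O)cc3OC(C)=O)c(=O)oc2c1 | intermediate
4 | 7-hydroxy-3-(2,4-dihydroxyphenyl)-2H-chromen-2-one | Oc1ccc2cc(-c3ccc(O)cc3O)c(=O)oc2c1 | intermediate
5 | 3-[2,4-bis(methoxymethoxy)phenyl]-7-(methoxymethoxy)-2H-chromen-2-one | COCOc1ccc2cc(-c3ccc(OCOC)cc3OCOC)c(=O)oc2c1 | intermediate
6 | (Z)-2-[2,4-bis(methoxymethoxy)phenyl]-3-[2-hydroxy-4-(methoxymethoxy)phenyl]prop-2-en-1-ol | OC/C(=C\c1ccc(OCOC)cc1O)c1ccc(OCOC)cc1OCOC | intermediate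
7 | 3-[2,4-bis(methoxymethoxy)phenyl]-7-(methoxymethoxy)-2H-chromene | COCOc1ccc2c(c1)OCC(c1ccc(OCOC)cc1OCOC)=C2 | intermediate
8 | (3R)-3-[2,4-bis(methoxymethoxy)phenyl]-7-(methoxymethoxy)chromane | COCOc1ccc2c(c1)OC[C@@H](c1ccc(OCOC)cc1OCOC)C2 | intermediate
9 | (3R)-6-bromo-3-[5-bromo-2,4-bis(methoxymethoxy)phenyl]-7-(methoxymethoxy)chromane | Brc1cc2c(cc1OCOC)OC[C@@H](c1cc(Br)c(OCOC)cc1OCOC)C2 | intermediate
10 | prenylboronic acid pinacol ester, 4,4,5,5-tetramethyl-2-(3-methylbut-2-en-1-yl)-1,3,2-dioxaborolane | CC(C)=CCB1OC(C)(C)C(C)(C)O1 | starting material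
11 | (3R)-3-[2,4-bis(methoxymethoxy)-5-(2-methylbut-3-en-2-yl)phenyl]-7-(methoxymethoxy)-6-(2-methylbut-3-en-2-yl)chromane | C=CC(C)(C)c1cc2c(cc1OCOC)OC[C@@H](c1cc(C(C)(C)C=C)c(OCOC)cc1OCOC)C2 | intermediate
12 | Manuifolin E, (3R)-3-[2,4-dihydroxy-5-(2-methylbut-3-en-2-yl)phenyl]-6-(2-methylbut-3-en-2-yl)chroman-7-ol | C=CC(C)(C)c1cc2c(cc1O)OC[C@@H](c1cc(C(C)(C)C=C)c(O)cc1O)C2 | target

Total step count: 9. Longest linear sequence: 9 steps (from 1 or 2 to 12); 10 enters at step 8.

Steps most likely to fail

Step 8. At carbons flanked by an ortho acetal oxygen, palladium may migrate to the primary allyl terminus before reductive elimination, which would transfer a linear prenyl group at one or both sites. The second coupling may also stall, or protodebromination may compete. Fallback, from 9 back to 11, building the same two aryl–quaternary carbon bonds by enolate arylation: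
- A twofold palladium-catalysed α-arylation of isobutyronitrile (Pd2(dba)3, P(t-Bu)3 or BINAP, NaHMDS, toluene, 80 °C) should give the bis(nitrile) 2-{(3R)-3-[5-(2-cyanopropan-2-yl)-2,4-bis(methoxymethoxy)phenyl]-7-(methoxymethoxy)chroman-6-yl}-2-methylpropanenitrile F1.
- DIBAL-H (toluene, −78 °C, buffered aqueous work-up) should reduce both nitriles to the non-enolisable bis(aldehyde) 2-{(3R)-3-[2,4-bis(methoxymethoxy)-5-(2-methyl-1-oxopropan-2-yl)phenyl]-7-(methoxymethoxy)chroman-6-yl}-2-methylpropanal F2.
- A double Wittig methylenation (Ph3PCH3Br, KOt-Bu, THF, 0 °C) should then return to 11.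

Step 6. The ortho-substituted aryl group at C3 may crowd the alkene and twist out of conjugation, leading to poor facial selectivity or slow turnover. Acidic iridium hydrides may also cause partial acetal loss. Fallback, from 7 back to 8, by resolution instead of asymmetric catalysis:
- Heterogeneous hydrogenation (H2, 1 atm, Pd/C, EtOAc) should give the racemic isoflavan rac-3-[2,4-bis(methoxymethoxy)phenyl]-7-(methoxymethoxy)chromane F3.
- Preparative chiral SFC on a polysaccharide phase should deliver 8 and set aside its enantiomer (3S)-3-[2,4-bis(methoxymethoxy)phenyl]-7-(methoxymethoxy)chromane F4.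

Step 9. The freed phenols may add across the neighbouring vinyl groups under acid, and formaldehyde-derived electrophiles may be captured by the unprotected resorcinol rings at C8 and C3′. Fallback, from 9 to 12, moving the acid step ahead of alkene installation and finishing with fluoride:
- Methanolic HCl at room temperature on 9 should give the triphenol (3R)-6-bromo-3-(5-bromo-2,4-dihydroxyphenyl)chroman-7-ol F5.
- TBSCl and imidazole in DMF should convert it into (3R)-6-bromo-3-[5-bromo-2,4-bis(tert-butyldimethylsilyloxy)phenyl]-7-(tert-butyldimethylsilyloxy)chromane F6.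
- The twofold γ-selective coupling with 10 under the conditions of step 8 should give (3R)-3-[2,4-bis(tert-butyldimethylsilyloxy)-5-(2-methylbut-3-en-2-yl)phenyl]-7-(tert-butyldimethylsilyloxy)-6-(2-methylbut-3-en-2-yl)chromane F7.
- TBAF buffered with AcOH (THF, 0 °C) should release 12 without any acid.

Further compounds
F1 | step 8 | 2-{(3R)-3-[5-(2-cyanopropan-2-yl)-2,4-bis(methoxymethoxy)phenyl]-7-(methoxymethoxy)chroman-6-yl}-2-methylpropanenitrile | N#CC(C)(C)c1cc2c(cc1OCOC)OC[C@@H](c1cc(C(C)(C)C#N)c(OCOC)cc1OCOC)C2
F2 | step 8 | 2-{(3R)-3-[2,4-bis(methoxymethoxy)-5-(2-methyl-1-oxopropan-2-yl)phenyl]-7-(methoxymethoxy)chroman-6-yl}-2-methylpropanal | O=CC(C)(C)c1cc2c(cc1OCOC)OC[C@@H](c1cc(C(C)(C)C=O)c(OCOC)cc1OCOC)C2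
F3 | step 6 | rac-3-[2,4-bis(methoxymethoxy)phenyl]-7-(methoxymethoxy)chromane | COCOc1ccc2c(c1)OCC(c1ccc(OCOC)cc1OCOC)C2
F4 | step 6 | (3S)-3-[2,4-bis(methoxymethoxy)phenyl]-7-(methoxymethoxy)chromane | COCOc1ccc2c(c1)OC[C@H](c1ccc(OCOC)cc1OCOC)C2
F5 | step 9 | (3R)-6-bromo-3-(5-bromo-2,4-dihydroxyphenyl)chroman-7-ol | Brc1cc2c(cc1O)OC[C@@H](c1cc(Br)c(O)cc1O)C2
F6 | step 9 | (3R)-6-bromo-3-[5-bromo-2,4-bis(tert-butyldimethylsilyloxy)phenyl]-7-(tert-butyldimethylsilyloxy)chromane | Brc1cc2c(cc1O[Si](C)(C)C(C)(C)C)OC[C@@H](c1cc(Br)c(O[Si](C)(C)C(C)(C)C)cc1O[Si](C)(C)C(C)(C)C)C2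
F7 | step 9 | (3R)-3-[2,4-bis(tert-butyldimethylsilyloxy)-5-(2-methylbut-3-en-2-yl)phenyl]-7-(tert-butyldimethylsilyloxy)-6-(2-methylbut-3-en-2-yl)chromane | C=CC(C)(C)c1cc2c(cc1O[Si](C)(C)C(C)(C)C)OC[C@@H](c1cc(C(C)(C)C=C)c(O[Si](C)(C)C(C)(C)C)cc1O[Si](C)(C)C(C)(C)C)C2
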